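**Strategy.** Ring A (C10, C1, C2, C3, C4, C5) is made last, from a five-membered ring that lacks C1. (R)-Pulegone supplies ring B with C8. Conjugate allylation and equilibration set C5, and two enolate alkylations build C9 and attach a side chain cut from (R)-citronellol. Ozonolysis and McMurry coupling then give a hydrindene with a C2=C10 double bond. In the key step dibromocarbene adds to this bond and the strained gem-dibromocyclopropane opens, inserting C1 between C2 and C10. The step exploits the trisubstituted C1=C10 alkene at the ring A/ring B junction: C1 arrives as a carbene carbon and the double bond ends up where the target has it.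

Key step: step 9

Remark on numbering: halimane numbering is used throughout. Ring A is C1–C5 and C10, ring B is C5–C10, the side chain is C11–C15 with C16 on C13; C17 is on C8, C18 and C19 on C4, C20 on C9. The target is (5S,8R,9R,13R).

Assumption: minor diastereomers from steps 1 and 6 are removed by chromatography; the cis/trans isomerism of 24 has no bearing on the route.

Step 1
Reactants: 1 (R)-(+)-pulegone
Product: 3 (2S,5R)-5-methyl-2-(2-methylpent-4-en-2-yl)cyclohexan-1-one, via C2-epimer mixture 2 (not isolated)
Conditions: allylSiMe3, TiCl4, CH2Cl2, −78 °C; then NaOMe (cat.), MeOH, rt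
Reagents that add atoms: allyltrimethylsilane, C=CC[Si](C)(C)C
Why: Hosomi–Sakurai conjugate allylation of the TiCl4-activated s-cis enone forms the quaternary C4, and methoxide equilibration of the epimerisable α-carbon (C5 of the target) should settle in the trans isomer with both ring substituents equatorial, as 8-substituted menthones do; C8 comes unchanged from 1.

Step 2
Reactants: 3 (2S,5R)-5-methyl-2-(2-methylpent-4-en-2-yl)cyclohexan-1-one
Product: 5 (2S,5R)-5,6-dimethyl-2-(2-methylpent-4-en-2-yl)cyclohexan-1-one (both C6 epimers), via lithium enolate 4 (not isolated)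
Conditions: LiN(iPr)2, THF, −78 °C; then MeI, −78 → 0 °C
Reagents that add atoms: iodomethane, CI
Why: Kinetic enolate formation with the hindered amide base should occur at the open α-methylene (C9) and not at C5–H next to the quaternary carbon, and SN2 methylation (enolate alkylation) brings in C20; the new center forms as an epimer mixture and is made planar again in step 6.

Step 3
Reactants: 6 (R)-(+)-β-citronellol
Product: 7 (R)-citronellyl triisopropylsilyl ether
Conditions: iPr3SiCl, imidazole, DMF, rt
Reagents that add atoms: triisopropylsilyl chloride, CC(C)[Si](Cl)(C(C)C)C(C)C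
Why: Imidazole-promoted silylation of the primary alcohol masks the future C15 oxygen for the basic and reductive steps ahead; no stereocenter is touched.

Step 4
Reactants: 7 (R)-citronellyl triisopropylsilyl ether
Product: 9 (R)-4-methyl-6-(triisopropylsilyloxy)hexanoic acid, via aldehyde 8 (not isolated)
Conditions: RuCl3 (cat.), NaIO4, CCl4/MeCN/H2O, rt
Reagents that add atoms: sodium periodate, [Na+].[O-]I(=O)(=O)=O; water, O
Why: RuO4-catalysed oxidative cleavage of the trisubstituted alkene gives the acid and acetone, the stereocenter lying two carbons away from the reacting site.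

Step 5
Reactants: 9 (R)-4-methyl-6-(triisopropylsilyloxy)hexanoic acid
Product: 11 (S)-(5-iodo-3-methylpentyloxy)triisopropylsilane, via acyl hypoiodite 10 (not isolated)
Conditions: PhI(OAc)2, I2, hν, cyclohexane, reflux
Reagents that add atoms: iodine, II
Why: Hunsdiecker-type iododecarboxylation: the acyl hypoiodite fragments under light to CO2 and a primary radical that is capped by iodine, which shortens the chain by one carbon without touching the stereocenter (the descriptor changes only because iodine outranks oxygen).

Step 6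
Reactants: 5 (2S,5R)-5,6-dimethyl-2-(2-methylpent-4-en-2-yl)cyclohexan-1-one; 11 (S)-(5-iodo-3-methylpentyloxy)triisopropylsilane
Product: 13 (2R,3R,6S)-2,3-dimethyl-2-[(3R)-3-methyl-5-(triisopropylsilyloxy)pentyl]-6-(2-methylpent-4-en-2-yl)cyclohexan-1-one, via lithium enolate 12 (not isolated)
Conditions: LiN(iPr)2, THF, −78 → 0 °C; then 11, HMPA, −78 °C → rt
Reagents that add atoms: none
Why: Kinetic enolisation again spares the shielded C5–H, and enolate alkylation (SN2) with the primary iodide should proceed by axial attack through a chair-like transition state on the enolate whose C5 and C8 substituents stay equatorial, placing the chain axial (cis to the C8 methyl) and C20 equatorial as in the target; the other half-chair would put the tertiary alkyl group at C5 pseudoaxial over the opposite face of C9.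

Step 7
Reactants: 13 (2R,3R,6S)-2,3-dimethyl-2-[(3R)-3-methyl-5-(triisopropylsilyloxy)pentyl]-6-(2-methylpent-4-en-2-yl)cyclohexan-1-one
Product: 15 3-methyl-3-[(1S,3R,4R)-3,4-dimethyl-3-[(3R)-3-methyl-5-(triisopropylsilyloxy)pentyl]-2-oxocyclohexyl]butanal, via ozonide 14 (not isolated)
Conditions: O3, CH2Cl2, −78 °C; then PPh3, −78 °C → rt
Reagents that add atoms: ozone, [O-][O+]=O
Why: Ozonolysis (1,3-dipolar cycloaddition, cycloreversion, reduction of the ozonide) cleaves the only C=C bond to the aldehyde that carries C2, while ketone and silyl ether are inert and the neutral conditions leave C5 alone.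

Step 8
Reactants: 15 3-methyl-3-[(1S,3R,4R)-3,4-dimethyl-3-[(3R)-3-methyl-5-(triisopropylsilyloxy)pentyl]-2-oxocyclohexyl]butanal
Product: 16 (5S,8R,9R,13R)-15-(triisopropylsilyloxy)-1-norhalim-2(10)-ene (bicyclo[4.3.0]non-1(9)-ene core)
Conditions: TiCl3(DME)1.5, Zn–Cu couple, DME, reflux, slow addition of 15
Reagents that add atoms: none
Why: McMurry coupling: low-valent titanium couples ketone and aldehyde intramolecularly to a titanium pinacolate and deoxygenates it to the C2=C10 alkene, five-membered ring closure helping against the hindrance at C10; C5 can no longer epimerise afterwards.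

Step 9
Reactants: 16 (5S,8R,9R,13R)-15-(triisopropylsilyloxy)-1-norhalim-2(10)-ene
Product: 18 (5S,8R,9R,13R)-1,2-dibromo-15-(triisopropylsilyloxy)halim-1(10)-ene (both C2 epimers), via gem-dibromocyclopropane 17 (not isolated)
Conditions: CHBr3, KOtBu, pentane, −20 °C → rt; then toluene, 60 °C
Reagents that add atoms: bromoform, BrC(Br)Br
Why: α-Elimination of HBr from bromoform gives dibromocarbene, which adds in a concerted [2+1] cycloaddition to the electron-rich C2=C10 bond; the resulting 6,6-dibromobicyclo[3.1.0]hexane unit then loses its endo bromide while the C2–C10 bond opens in a disrotatory two-electron electrocyclic process to a 2-bromoallyl cation (C10–C1–C2), which bromide captures at C2. The closest known reaction type is the dihalocarbene ring expansion of cyclopentenes to 2,3-dihalocyclohexenes. Ring A is not closed by a new cyclisation: the five-membered ring (C10, C2, C3, C4, C5) grows by one atom when the zero-atom bridge of the cyclopropane breaks, driven by release of cyclopropane strain. No lasting stereocenter is formed, since the C2–Br epimers are levelled in step 10 and C5, C8, C9 and C13 are not involved. The step needs bromide return at C2 and not at C10, and no proton loss toward C5; the quaternary C9 shields C10, capture at the secondary terminus gives the more substituted C1=C10 alkene, and the non-polar medium keeps the ion pair tight. The position of the double bond is secured by the mechanism, because the carbene carbon C1 must become the central carbon of the allyl unit.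

Step 10
Reactants: 18 (5S,8R,9R,13R)-1,2-dibromo-15-(triisopropylsilyloxy)halim-1(10)-ene
Product: 20 (5S,8R,9R,13R)-15-(triisopropylsilyloxy)halim-1(10)-ene, via vinyl bromide 19 (not isolated)
Conditions: Bu3SnH, AIBN (cat.), toluene, 100 °C
Reagents that add atoms: none
Why: Radical-chain dehalogenation with the stannane: the allylic bromide goes first through a 2-bromoallyl radical that should take hydrogen at the less hindered secondary terminus C2 (keeping the C1=C10 bond), and the vinyl bromide is then reduced through a σ-vinyl radical at C1; no stereocenter is formed.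

Step 11
Reactants: 20 (5S,8R,9R,13R)-15-(triisopropylsilyloxy)halim-1(10)-ene
Product: 21 (5S,8R,9R,13R)-halim-1(10)-en-15-ol
Conditions: Bu4NF, THF, rt
Reagents that add atoms: none
Why: Fluoride-induced desilylation (Si–F bond formation) frees the primary alcohol without affecting the alkene or any stereocenter.

Step 12
Reactants: 21 (5S,8R,9R,13R)-halim-1(10)-en-15-ol
Product: 23 (5S,8R,9R,13R)-halim-1(10)-en-15-oic acid, via aldehyde 22 (not isolated)
Conditions: TEMPO (cat.), PhI(OAc)2, MeCN/H2O, rt
Reagents that add atoms: water, O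
Why: Oxoammonium-mediated (TEMPO/PhI(OAc)2) oxidation takes the primary alcohol to the aldehyde and, through its hydrate, to the acid; an isolated trisubstituted alkene is inert to it and the β-stereocenter C13 cannot epimerise.

Step 13
Reactants: 23 (5S,8R,9R,13R)-halim-1(10)-en-15-oic acid; 24 cis-2-phenyl-1,3-dioxan-5-ol
Product: 25 cis-2-phenyl-1,3-dioxan-5-yl (5S,8R,9R,13R)-halim-1(10)-en-15-oate
Conditions: EDC·HCl, DMAP (cat.), CH2Cl2, 0 °C → rt
Reagents that add atoms: none
Why: Steglich esterification (carbodiimide activation, acyl transfer by DMAP) acylates the only free hydroxyl of the 1,3-protected glycerol, so the ester sits at O-2 by construction.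

Step 14
Reactants: 25 cis-2-phenyl-1,3-dioxan-5-yl (5S,8R,9R,13R)-halim-1(10)-en-15-oate
Product: 27 1,3-dihydroxypropan-2-yl (5S,8R,9R,13R)-halim-1(10)-en-15-oate (CNP0174907.2), via cyclic borate 26 (not isolated)
Conditions: B(OMe)3, B(OH)3 (cat.), 100 °C, sealed tube; then H2O, rt
Reagents that add atoms: none
Why: Transacetalisation with trimethyl borate removes the benzylidene group as its dimethyl acetal and holds the 1,3-diol as a cyclic borate, which blocks 2→1 acyl migration until mild hydrolysis releases the target.

**Compound list**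

1 | (R)-(+)-pulegone, (5R)-5-methyl-2-(propan-2-ylidene)cyclohexan-1-one | C[C@@H]1CCC(=C(C)C)C(=O)C1 | starting material
2 | (5R)-5-methyl-2-(2-methylpent-4-en-2-yl)cyclohexan-1-one, both C2 epimers | C=CCC(C)(C)C1CC[C@@H](C)CC1=O | intermediate
3 | (2S,5R)-5-methyl-2-(2-methylpent-4-en-2-yl)cyclohexan-1-one (trans, both substituents equatorial) | C=CCC(C)(C)[C@@H]1CC[C@@H](C)CC1=O | intermediate
4 | lithium enolate of 3 toward the CH2 group | C=CCC(C)(C)[C@@H]1CC[C@@H](C)C=C1O[Li] | intermediate
5 | (2S,5R)-5,6-dimethyl-2-(2-methylpent-4-en-2-yl)cyclohexan-1-one, both C6 epimers | C=CCC(C)(C)[C@@H]1CC[C@@H](C)C(C)C1=O | intermediate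
6 | (R)-(+)-β-citronellol | C[C@H](CCC=C(C)C)CCO | starting material
7 | (R)-citronellyl triisopropylsilyl ether | C[C@H](CCC=C(C)C)CCO[Si](C(C)C)(C(C)C)C(C)C | intermediate
8 | (R)-4-methyl-6-(triisopropylsilyloxy)hexanal | C[C@H](CCC=O)CCO[Si](C(C)C)(C(C)C)C(C)C | intermediate
9 | (R)-4-methyl-6-(triisopropylsilyloxy)hexanoic acid | C[C@H](CCC(=O)O)CCO[Si](C(C)C)(C(C)C)C(C)C | intermediate
10 | acyl hypoiodite of 9 | C[C@H](CCC(=O)OI)CCO[Si](C(C)C)(C(C)C)C(C)C | intermediate
11 | (S)-(5-iodo-3-methylpentyloxy)triisopropylsilane | C[C@H](CCI)CCO[Si](C(C)C)(C(C)C)C(C)C | intermediate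
12 | lithium enolate of 5 toward the methyl-bearing carbon | C=CCC(C)(C)[C@@H]1CC[C@@H](C)C(C)=C1O[Li] | intermediate
13 | (2R,3R,6S)-2,3-dimethyl-2-[(3R)-3-methyl-5-(triisopropylsilyloxy)pentyl]-6-(2-methylpent-4-en-2-yl)cyclohexan-1-one | C[C@H](CC[C@@]1(C)C(=O)[C@H](C(C)(C)CC=C)CC[C@H]1C)CCO[Si](C(C)C)(C(C)C)C(C)C | intermediate
14 | ozonide (1,2,4-trioxolane) of the allyl group of 13 | C[C@H](CC[C@@]1(C)C(=O)[C@H](C(C)(C)CC2OCOO2)CC[C@H]1C)CCO[Si](C(C)C)(C(C)C)C(C)C | intermediate
15 | 3-methyl-3-[(1S,3R,4R)-3,4-dimethyl-3-[(3R)-3-methyl-5-(triisopropylsilyloxy)pentyl]-2-oxocyclohexyl]butanal | C[C@H](CC[C@@]1(C)C(=O)[C@H](C(C)(C)CC=O)CC[C@H]1C)CCO[Si](C(C)C)(C(C)C)C(C)C | intermediate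
16 | (5S,8R,9R,13R)-15-(triisopropylsilyloxy)-1-norhalim-2(10)-ene (five-membered ring C10, C2, C3, C4, C5 fused to ring B) | C[C@H](CC[C@@]1(C)C2=CCC(C)(C)[C@@H]2CC[C@H]1C)CCO[Si](C(C)C)(C(C)C)C(C)C | intermediate
17 | dibromocarbene adduct of 16 across C2=C10 (cyclopropane C10, C1, C2; C1 carries both bromines) | C[C@H](CC[C@@]1(C)C23C(Br)(Br)C2CC(C)(C)[C@@H]3CC[C@H]1C)CCO[Si](C(C)C)(C(C)C)C(C)C | intermediate
18 | (5S,8R,9R,13R)-1,2-dibromo-15-(triisopropylsilyloxy)halim-1(10)-ene, both C2 epimers | C[C@H](CC[C@@]1(C)C2=C(Br)C(Br)CC(C)(C)[C@@H]2CC[C@H]1C)CCO[Si](C(C)C)(C(C)C)C(C)C | intermediate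
19 | (5S,8R,9R,13R)-1-bromo-15-(triisopropylsilyloxy)halim-1(10)-ene | C[C@H](CC[C@@]1(C)C2=C(Br)CCC(C)(C)[C@@H]2CC[C@H]1C)CCO[Si](C(C)C)(C(C)C)C(C)C | intermediate
20 | (5S,8R,9R,13R)-15-(triisopropylsilyloxy)halim-1(10)-ene | C[C@H](CC[C@@]1(C)C2=CCCC(C)(C)[C@@H]2CC[C@H]1C)CCO[Si](C(C)C)(C(C)C)C(C)C | intermediate
21 | (5S,8R,9R,13R)-halim-1(10)-en-15-ol | C[C@H](CC[C@@]1(C)C2=CCCC(C)(C)[C@@H]2CC[C@H]1C)CCO | intermediate
22 | (5S,8R,9R,13R)-halim-1(10)-en-15-al | C[C@H](CC[C@@]1(C)C2=CCCC(C)(C)[C@@H]2CC[C@H]1C)CC=O | intermediate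
23 | (5S,8R,9R,13R)-halim-1(10)-en-15-oic acid | C[C@H](CC[C@@]1(C)C2=CCCC(C)(C)[C@@H]2CC[C@H]1C)CC(=O)O | intermediate
24 | cis-2-phenyl-1,3-dioxan-5-ol (1,3-O-benzylidene glycerol) | O[C@H]1CO[C@@H](c2ccccc2)OC1 | starting material
25 | cis-2-phenyl-1,3-dioxan-5-yl (5S,8R,9R,13R)-halim-1(10)-en-15-oate | C[C@H](CC[C@@]1(C)C2=CCCC(C)(C)[C@@H]2CC[C@H]1C)CC(=O)O[C@H]1CO[C@@H](c2ccccc2)OC1 | intermediate
26 | 2-methoxy-1,3,2-dioxaborinan-5-yl (5S,8R,9R,13R)-halim-1(10)-en-15-oate | C[C@H](CC[C@@]1(C)C2=CCCC(C)(C)[C@@H]2CC[C@H]1C)CC(=O)OC1COB(OC)OC1 | intermediate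
27 | 1,3-dihydroxypropan-2-yl (5S,8R,9R,13R)-halim-1(10)-en-15-oate (CNP0174907.2) | C[C@H](CC[C@@]1(C)C2=CCCC(C)(C)[C@@H]2CC[C@H]1C)CC(=O)OC(CO)CO | target

**Total step count:** 14. **Longest linear sequence:** 12 steps (steps 3 to 14, from 6).

**Steps most likely to fail**

Step 9 (key step). The carbene may be taken up only slowly by the C2=C10 bond, which is shielded by the quaternary C9. The alkoxide may also strip HBr from the allylic bromide, or the allyl cation may lose a proton toward C5. Fallback, from 16 back to 20: carbene addition and ring opening are separated and no alkoxide is used. Dichlorocarbene made under phase transfer (CHCl3, 50% aqueous NaOH, BnEt3NCl) should give the gem-dichlorocyclopropane F1, which is stable enough to isolate. Heating F1 in xylene at 140 °C should open it by the same electrocyclic process to the 1,2-dichlorohalim-1(10)-ene silyl ether F2. Li in t-BuOH/THF should then remove the allylic and the vinylic chlorine by dissolving-metal reduction to give 20.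

Step 6. The tetrasubstituted enolate may alkylate slowly with an unactivated iodide, and equatorial attack or O-alkylation may compete, so the facial selectivity at C9 may be poor. Fallback, from 1 and 11 back to 13: both alkylations are moved ahead of the conjugate addition. Kinetic α′-deprotonation of 1 (LiN(iPr)2, THF, −78 °C) and alkylation with 11 should give the 6-alkylpulegone F3. A second deprotonation and MeI should give the 6-alkyl-6-methylpulegone F4, the methyl group entering anti to the pseudoaxial C8 methyl of the cross-conjugated enolate. Hosomi–Sakurai allylation of F4 and base equilibration at C5 then lead to 13. This order gives C9 with the usual trans control but leaves C5 to an equilibration next to a quaternary carbon.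

Step 8. The reductive coupling may stall at the pinacol stage because of the hindrance at C10, and C5 may epimerise through a titanium enolate before the ring closes. Fallback, from 13 back to 16 (it also bypasses step 7): methylenation of the ketone with Cp2TiMe2 (toluene, 70 °C) should give the 1,6-diene F5. Ring-closing metathesis with the second-generation Grubbs catalyst (CH2Cl2, 40 °C) should then close the same cyclopentene with loss of ethene.

**Further compounds**

F1 | step 9 | dichlorocarbene adduct of 16 across C2=C10 | C[C@H](CC[C@@]1(C)C23C(Cl)(Cl)C2CC(C)(C)[C@@H]3CC[C@H]1C)CCO[Si](C(C)C)(C(C)C)C(C)C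
F2 | step 9 | (5S,8R,9R,13R)-1,2-dichloro-15-(triisopropylsilyloxy)halim-1(10)-ene, both C2 epimers | C[C@H](CC[C@@]1(C)C2=C(Cl)C(Cl)CC(C)(C)[C@@H]2CC[C@H]1C)CCO[Si](C(C)C)(C(C)C)C(C)C
F3 | step 6 | (5R)-5-methyl-6-[(3R)-3-methyl-5-(triisopropylsilyloxy)pentyl]-2-(propan-2-ylidene)cyclohexan-1-one, both C6 epimers | C[C@H](CCC1C(=O)C(=C(C)C)CC[C@H]1C)CCO[Si](C(C)C)(C(C)C)C(C)C
F4 | step 6 | (5R,6R)-5,6-dimethyl-6-[(3R)-3-methyl-5-(triisopropylsilyloxy)pentyl]-2-(propan-2-ylidene)cyclohexan-1-one | C[C@H](CC[C@@]1(C)C(=O)C(=C(C)C)CC[C@H]1C)CCO[Si](C(C)C)(C(C)C)C(C)C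
F5 | step 8 | methylene analogue of 13 (C10=CH2 in place of C10=O) | C[C@H](CC[C@@]1(C)C(=C)[C@H](C(C)(C)CC=C)CC[C@H]1C)CCO[Si](C(C)C)(C(C)C)C(C)C
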